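**Strategy.** The oxolane ring (O1, C2–C5) is cut at O1–C2 and C3–C4. C2–C3 comes from an arylidene malonate; O1–C5–C4 with its one-carbon handle (the future C7') comes from racemic 2-vinyloxirane. A palladium-catalysed zwitterionic π-allyl (3+2) cycloaddition forms both bonds, closes the ring and sets C2 and C4 (2,4-cis) in one operation, with the ligand converging both epoxide enantiomers. The precursors are dimethyl 4-(benzyloxy)benzylidenemalonate and the epoxide. Afterwards the geminal diester is trimmed to the all-trans C3 ester, the vinyl group becomes the anisyl ketone, C7' is set by reduction, and the phenol is unmasked before acetylation.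

Key step: step 2

Remark: the ring is numbered O1, C2 (aryl), C3, C4, C5, with C7' the carbinol carbon on C4 and C9 the carbon on C3; the (R,R) ligand, N,N'-[(1R,2R)-cyclohexane-1,2-diyl]bis[2-(diphenylphosphanyl)benzamide], is assumed to deliver (4R), and its antipode would be used if a first run showed the opposite sense.

**Step 1**
Reactants: 1 4-(benzyloxy)benzaldehyde; 2 dimethyl malonate
Product: 3 dimethyl 2-[4-(benzyloxy)benzylidene]malonate
Conditions: piperidine (0.1 equiv), AcOH (0.1 equiv), toluene, reflux, Dean–Stark
Reagents that add atoms: none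
Why: Knoevenagel condensation: piperidinium acetate catalyses addition of the malonate to the aldehyde and dehydration, azeotropic removal of water drives it to completion, and the two identical esters leave no alkene geometry to control.

**Step 2**
Reactants: 3 dimethyl 2-[4-(benzyloxy)benzylidene]malonate; 4 2-vinyloxirane (racemic)
Product: 5 dimethyl (2S,4R)-2-[4-(benzyloxy)phenyl]-4-ethenyloxolane-3,3-dicarboxylate (2,4-cis)
Conditions: Pd2(dba)3·CHCl3 (2.5 mol%), (R,R)-DACH-phenyl ligand (7.5 mol%), CH2Cl2, rt, slow addition of 4 (1.5 equiv)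
Reagents that add atoms: none
Why: Zerovalent palladium ionises either enantiomer of 4 to a zwitterionic π-allylpalladium alkoxide, whose oxygen adds reversibly to the benzylidene carbon of 3 (oxa-Michael, O1–C2), and the malonate carbanion then attacks the internal allyl carbon (C3–C4). The closest known reaction type is the palladium-catalysed formal (3+2) cycloaddition of vinyl epoxides with doubly activated alkenes, run here as a dynamic kinetic asymmetric transformation. The oxolane closes by a 5-exo attack on the allyl unit, which leaves the vinyl group outside the ring; attack at the allyl terminus would be a 7-endo closure and is not expected to compete. C4 is set by the chiral ligand, because π–σ–π equilibration of the diastereomeric allyl complexes outpaces ring closure (a Curtin–Hammett situation), so both enantiomers of 4 should converge on a single configuration. C2 is set relative to C4 in the ring-closing transition state, where aryl and allyl both lie pseudo-equatorial (2,4-cis), and reversibility of the oxa-Michael step lets this preference decide. The step therefore needs branched regioselectivity, 2,4-cis diastereoselectivity and enantioselectivity, which the short three-atom tether, the doubly activated acceptor with two identical esters (C3 not yet stereogenic) and the ligand secure.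

**Step 3**
Reactants: 5 dimethyl (2S,4R)-2-[4-(benzyloxy)phenyl]-4-ethenyloxolane-3,3-dicarboxylate
Product: 6 methyl (2R,3R,4R)-2-[4-(benzyloxy)phenyl]-4-ethenyloxolane-3-carboxylate (all-trans)
Conditions: LiCl (2 equiv), H2O (2 equiv), DMSO, 150 °C
Reagents that add atoms: none
Why: Krapcho dealkoxycarbonylation: chloride removes one ester methyl by SN2 attack, the carboxylate loses CO2, and the C3 ester enolate is protonated and equilibrated under the hot, weakly basic conditions to the epimer whose ester is trans to both the C2 aryl and the C4 vinyl group (these share one face), so C3 is set under thermodynamic control while C2 and C4 are untouched.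

**Step 4**
Reactants: 6 methyl (2R,3R,4R)-2-[4-(benzyloxy)phenyl]-4-ethenyloxolane-3-carboxylate
Product: 8 methyl (2R,3R,4R)-2-[4-(benzyloxy)phenyl]-4-formyloxolane-3-carboxylate, via ozonide 7 (not isolated)
Conditions: O3, CH2Cl2, −78 °C (Sudan Red 7B end point); then PPh3, −78 °C → rt
Reagents that add atoms: ozone, [O-][O+]=O
Why: Ozonolysis by the Criegee mechanism cleaves the only C=C bond, the indicator end point protects the benzyloxyarene from excess ozone, and phosphine reduction of ozonide 7 releases the aldehyde under neutral conditions that should neither epimerise C4 nor open the ring by β-elimination.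

**Step 5**
Reactants: 8 methyl (2R,3R,4R)-2-[4-(benzyloxy)phenyl]-4-formyloxolane-3-carboxylate; 9 (4-methoxyphenyl)magnesium bromide
Product: 10 methyl (2R,3R,4R)-2-[4-(benzyloxy)phenyl]-4-[hydroxy(4-methoxyphenyl)methyl]oxolane-3-carboxylate (both C7' epimers)
Conditions: 9 (1.2 equiv, THF solution), THF, −78 °C; then H2O (pH 7 buffer)
Reagents that add atoms: none
Why: Grignard 1,2-addition, which at −78 °C should be selective for the aldehyde over the methyl ester (no lactone forms because it would be trans-fused); the C7' epimers are carried on together because this centre is erased in step 6.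

**Step 6**
Reactants: 10 methyl (2R,3R,4R)-2-[4-(benzyloxy)phenyl]-4-[hydroxy(4-methoxyphenyl)methyl]oxolane-3-carboxylate
Product: 11 methyl (2R,3R,4R)-2-[4-(benzyloxy)phenyl]-4-(4-methoxybenzoyl)oxolane-3-carboxylate
Conditions: Dess–Martin periodinane (1.3 equiv), pyridine, CH2Cl2, 0 °C → rt
Reagents that add atoms: none
Why: Dess–Martin oxidation of the secondary benzylic alcohol under pyridine-buffered, non-basic conditions converts both epimers into one ketone and should leave the β-alkoxy ketone, the ester and the C3 and C4 centres intact.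

**Step 7**
Reactants: 11 methyl (2R,3R,4R)-2-[4-(benzyloxy)phenyl]-4-(4-methoxybenzoyl)oxolane-3-carboxylate
Product: 12 methyl (2R,3R,4R)-2-[4-(benzyloxy)phenyl]-4-[(S)-hydroxy(4-methoxyphenyl)methyl]oxolane-3-carboxylate
Conditions: 2-methyl-CBS-oxazaborolidine (0.2 equiv, handedness selected for 7'S), BH3·SMe2 (1.0 equiv), THF, −20 °C; then MeOH
Reagents that add atoms: none
Why: Corey–Bakshi–Shibata reduction: with the aryl group as the large substituent the appropriate oxazaborolidine enantiomer directs hydride to the carbonyl face that gives the (7'S)-alcohol, which is also the face favoured by Felkin–Anh control from C4 (C3 as the large group anti to hydride, C4–H next to the aryl group), so catalyst and substrate should reinforce each other, while borane leaves the ester alone at this temperature.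

**Step 8**
Reactants: 12 methyl (2R,3R,4R)-2-[4-(benzyloxy)phenyl]-4-[(S)-hydroxy(4-methoxyphenyl)methyl]oxolane-3-carboxylate
Product: 13 (S)-{(3R,4S,5R)-5-[4-(benzyloxy)phenyl]-4-(hydroxymethyl)oxolan-3-yl}(4-methoxyphenyl)methanol
Conditions: LiAlH4 (1.5 equiv), THF, 0 °C; then H2O
Reagents that add atoms: none
Why: LiAlH4 ester reduction to the primary alcohol at C9; hydride addition is much faster than enolisation, so C3 keeps its configuration and no other group reacts.

**Step 9**
Reactants: 13 (S)-{(3R,4S,5R)-5-[4-(benzyloxy)phenyl]-4-(hydroxymethyl)oxolan-3-yl}(4-methoxyphenyl)methanol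
Product: 14 4-{(2R,3S,4R)-3-(hydroxymethyl)-4-[(S)-hydroxy(4-methoxyphenyl)methyl]oxolan-2-yl}phenol
Conditions: H2 (1 atm), 10% Pd/C, EtOAc, rt, stopped at full conversion
Reagents that add atoms: none
Why: Catalytic hydrogenolysis of the aryl benzyl ether, which in a neutral solvent is much faster than cleavage of the free C7' benzylic alcohol or of the benzylic O1–C2 ring bond; it is placed before acetylation because an anisyl-type benzylic acetate would itself be prone to hydrogenolysis.

**Step 10**
Reactants: 14 4-{(2R,3S,4R)-3-(hydroxymethyl)-4-[(S)-hydroxy(4-methoxyphenyl)methyl]oxolan-2-yl}phenol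
Product: 15 4-{(2R,3S,4R)-3-(acetoxymethyl)-4-[(S)-acetoxy(4-methoxyphenyl)methyl]oxolan-2-yl}phenyl acetate
Conditions: Ac2O (4 equiv), pyridine, DMAP (cat.), CH2Cl2, 0 °C → rt
Reagents that add atoms: acetic anhydride, CC(=O)OC(C)=O
Why: DMAP-catalysed nucleophilic acyl transfer (exhaustive acetylation) esterifies the phenol, the primary alcohol and the hindered benzylic alcohol without touching any stereocentre.

**Step 11**
Reactants: 15 4-{(2R,3S,4R)-3-(acetoxymethyl)-4-[(S)-acetoxy(4-methoxyphenyl)methyl]oxolan-2-yl}phenyl acetate
Product: 16 (S)-[(3R,4S,5R)-4-(acetoxymethyl)-5-(4-hydroxyphenyl)oxolan-3-yl](4-methoxyphenyl)methyl acetate (target)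
Conditions: NH4OAc, MeOH/H2O (4:1), rt
Reagents that add atoms: none
Why: Chemoselective transesterification of the aryl acetate: phenoxide is a far better leaving group than an alkoxide, so under neutral ammonium acetate catalysis in aqueous methanol only the phenolic ester should be cleaved while the two alkyl acetates, including the sensitive C7' acetate, remain.

**Compound list**
1 | 4-(benzyloxy)benzaldehyde | O=Cc1ccc(OCc2ccccc2)cc1 | starting material
2 | dimethyl malonate | COC(=O)CC(=O)OC | starting material
3 | dimethyl 2-[4-(benzyloxy)benzylidene]malonate | COC(=O)C(=Cc1ccc(OCc2ccccc2)cc1)C(=O)OC | intermediate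
4 | 2-vinyloxirane (racemic) | C=CC1CO1 | starting material
5 | dimethyl (2S,4R)-2-[4-(benzyloxy)phenyl]-4-ethenyloxolane-3,3-dicarboxylate (2,4-cis) | C=C[C@H]1CO[C@@H](c2ccc(OCc3ccccc3)cc2)C1(C(=O)OC)C(=O)OC | intermediate
6 | methyl (2R,3R,4R)-2-[4-(benzyloxy)phenyl]-4-ethenyloxolane-3-carboxylate (all-trans) | C=C[C@H]1CO[C@@H](c2ccc(OCc3ccccc3)cc2)[C@@H]1C(=O)OC | intermediate
7 | methyl (2R,3R,4R)-2-[4-(benzyloxy)phenyl]-4-(1,2,4-trioxolan-3-yl)oxolane-3-carboxylate (ozonide, trioxolane carbon uncontrolled, formed in the flask) | C1OOC(O1)[C@H]2CO[C@@H](c3ccc(OCc4ccccc4)cc3)[C@@H]2C(=O)OC | intermediate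
8 | methyl (2R,3R,4R)-2-[4-(benzyloxy)phenyl]-4-formyloxolane-3-carboxylate | O=C[C@H]1CO[C@@H](c2ccc(OCc3ccccc3)cc2)[C@@H]1C(=O)OC | intermediate
9 | (4-methoxyphenyl)magnesium bromide (commercial THF solution) | COc1ccc([Mg]Br)cc1 | starting material
10 | methyl (2R,3R,4R)-2-[4-(benzyloxy)phenyl]-4-[hydroxy(4-methoxyphenyl)methyl]oxolane-3-carboxylate (both C7' epimers) | COc1ccc(C(O)[C@H]2CO[C@@H](c3ccc(OCc4ccccc4)cc3)[C@@H]2C(=O)OC)cc1 | intermediate
11 | methyl (2R,3R,4R)-2-[4-(benzyloxy)phenyl]-4-(4-methoxybenzoyl)oxolane-3-carboxylate | COc1ccc(C(=O)[C@H]2CO[C@@H](c3ccc(OCc4ccccc4)cc3)[C@@H]2C(=O)OC)cc1 | intermediate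
12 | methyl (2R,3R,4R)-2-[4-(benzyloxy)phenyl]-4-[(S)-hydroxy(4-methoxyphenyl)methyl]oxolane-3-carboxylate | COc1ccc([C@@H](O)[C@H]2CO[C@@H](c3ccc(OCc4ccccc4)cc3)[C@@H]2C(=O)OC)cc1 | intermediate
13 | (S)-{(3R,4S,5R)-5-[4-(benzyloxy)phenyl]-4-(hydroxymethyl)oxolan-3-yl}(4-methoxyphenyl)methanol | COc1ccc([C@@H](O)[C@H]2CO[C@@H](c3ccc(OCc4ccccc4)cc3)[C@@H]2CO)cc1 | intermediate
14 | 4-{(2R,3S,4R)-3-(hydroxymethyl)-4-[(S)-hydroxy(4-methoxyphenyl)methyl]oxolan-2-yl}phenol | COc1ccc([C@@H](O)[C@H]2CO[C@@H](c3ccc(O)cc3)[C@@H]2CO)cc1 | intermediate
15 | 4-{(2R,3S,4R)-3-(acetoxymethyl)-4-[(S)-acetoxy(4-methoxyphenyl)methyl]oxolan-2-yl}phenyl acetate | COc1ccc([C@@H](OC(C)=O)[C@H]2CO[C@@H](c3ccc(OC(C)=O)cc3)[C@@H]2COC(C)=O)cc1 | intermediate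
16 | (S)-[(3R,4S,5R)-4-(acetoxymethyl)-5-(4-hydroxyphenyl)oxolan-3-yl](4-methoxyphenyl)methyl acetate | COc1ccc([C@@H](OC(C)=O)[C@H]2CO[C@@H](c3ccc(O)cc3)[C@@H]2COC(C)=O)cc1 | target

**Step count.** Total: 11 steps. Longest linear sequence: 11 steps (1 → 16).

**Steps most likely to fail**

Step 2. The electron-rich, only moderately electrophilic arylidene malonate may capture the zwitterion too slowly, so that the epoxide isomerises or oligomerises, or enantio- and 2,4-cis selectivity may erode. The fallback sets out from 1 and 4 and changes the acceptor and the later decarboxylation. Compound 1 is condensed with Meldrum's acid to the much more electrophilic 5-[4-(benzyloxy)benzylidene]-2,2-dimethyl-1,3-dioxane-4,6-dione F1. The same palladium/ligand system should then join F1 and 4 to the spiro adduct (1S,4R)-1-[4-(benzyloxy)phenyl]-4-ethenyl-8,8-dimethyl-2,7,9-trioxaspiro[4.5]decane-6,10-dione F2. Heating F2 in methanol/pyridine (about 100 °C, closed vessel) opens the dioxanedione and expels acetone and CO2, and C3 equilibrates to the all-trans ester. The fallback returns to the route at 6 and makes step 3 unnecessary.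

Step 3. At 150 °C the C3 ester enolate may expel the ring oxygen by β-elimination (ring opening), or C3 may not equilibrate fully. The fallback sets out from 5 and replaces halide dealkylation by hydrolysis and acid decarboxylation. One equivalent of KOH in aqueous methanol at room temperature, then HCl, gives the half-acid (2S,4R)-2-[4-(benzyloxy)phenyl]-4-ethenyl-3-(methoxycarbonyl)oxolane-3-carboxylic acid F3; the quaternary C3 cannot enolise, and either C3 epimer serves. F3 is decarboxylated in toluene at about 100 °C through the cyclic six-centre transition state, which releases the ester as its enol and not as a hot free enolate. A trace of DBU at room temperature would complete equilibration. The fallback returns at 6.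

Step 7. Hydride delivery to the C7' carbonyl may show poor facial selectivity, most plausibly if the C4 centre opposes the catalyst.

**Further compounds**
F1 | step 2 | 5-[4-(benzyloxy)benzylidene]-2,2-dimethyl-1,3-dioxane-4,6-dione | CC1(C)OC(=O)C(=Cc2ccc(OCc3ccccc3)cc2)C(=O)O1
F2 | step 2 | (1S,4R)-1-[4-(benzyloxy)phenyl]-4-ethenyl-8,8-dimethyl-2,7,9-trioxaspiro[4.5]decane-6,10-dione | C=C[C@H]1CO[C@@H](c2ccc(OCc3ccccc3)cc2)C12C(=O)OC(C)(C)OC2=O
F3 | step 3 | (2S,4R)-2-[4-(benzyloxy)phenyl]-4-ethenyl-3-(methoxycarbonyl)oxolane-3-carboxylic acid (either C3 epimer) | C=C[C@H]1CO[C@@H](c2ccc(OCc3ccccc3)cc2)C1(C(=O)O)C(=O)OC
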